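# Proposed synthesis of CNP0298534.1 (21) by a peroxycarbenium–homoenolate [3+3] annulation

Positional numbering runs from the carboxyl carbon C1; the ring is C3–C4–C5–C6–O1–O2. Compound numbers are those of the steps below.

## The problem

Target 21 is a 3,6-disubstituted 1,2-dioxane in which C3 carries the acetic acid arm (C2–C1) and C6 is a peroxyketal carbon bearing a methoxy group and a sixteen-carbon chain whose C10–C13 segment is an (E)-enyne. Only one ring has to be made, but its O–O bond tolerates neither reductants, low-valent metals under forcing conditions nor strong base, and the ketal tolerates no aqueous acid. There are two stereocentres, C3 (S) and C6 (R); C6 is anomeric, and acidic methanol equilibrates it to the isomer with axial methoxy and both carbon substituents equatorial, which is the relative configuration of 21. C3 can therefore control C6, but nothing in the molecule controls C3. C3 is a secondary peroxy carbon β to the carboxyl group, so a base that enolises the carbonyl can expel the peroxide (the reverse of a peroxide conjugate addition) and erase C3. The enyne is a good π-nucleophile and is easily oxidised, so it should arrive after all cationic chemistry. The enabling feature is the polarity pattern of the ring carbons: C3 is at the aldehyde oxidation level and flanked by O2, so it can be a peroxycarbenium ion, while C4 is β to the ketal carbon C6, so C4–C5–C6 is a ketone homoenolate that a donor cyclopropane can deliver. C3–O2–O1 and C4–C5–C6 are then the two three-atom halves of a [3+3] annulation.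

## Retrosynthesis

**21 from 20.** The last cut is the C1 acyl–nitrogen bond, tracing acid 21 to the N-acyl oxazolidinone 20. A methyl ester would be cleaved equally late, but the 4-benzyloxazolidinone does two more jobs: it makes the two C3 configurations diastereomers, hence separable, and as a chelating group it offers the C3 cation of the key step a preferred face. The forward reaction must cleave the exocyclic acyl group without β-elimination of the peroxide.

**20 from 16 and 19.** The C11–C12 bond between the sp and sp2 carbons is cut, giving terminal alkyne 16 and (E)-1-iodoundec-1-ene 19. A cut at C12=C13 would need an olefination with uncertain geometry, and a cut at C9–C10 would need an acetylide, a strong base, next to the peroxide. The chosen cut postpones the nucleophilic enyne until the cationic step is over and takes the E geometry from 19, made from undec-1-yne 17 by hydrozirconation and iodination through 18. The coupling must leave the O–O bond intact.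

**16 from 15.** The alkynyl C–Si bond is cut. The triisopropylsilyl cap of 15 lets the alkyne pass the titanium, hydride and Lewis acid steps. The forward reaction needs fluoride that is not basic enough to damage the β-peroxy imide.

**15 from 14.** No skeletal bond is cut here; only the configuration at C6 is released. The single isomer 15 is traced to 14, the same 3S compound as the mixture of its two C6 epimers, because acidic methanol converges both epimers on the anomerically preferred one. This relieves the ring-forming step of any demand at C6 and asks of the forward reaction only a clean equilibration that leaves C3 and the imide alone.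

**14 from 5, 11 and 12.** The ring is cut at three bonds at once, C3–O2, C3–C4 and C6–O1. This gives acetal 5 (C1–C3 with the auxiliary), bis(trimethylsilyl) peroxide 12 (O1–O2) and methoxycyclopropane 11 (C4–C11 with the capped alkyne); the monoperoxyacetal 13 is the species that ionises. One-bond cuts at C6–O1 or C3–O2 leave a free hydroperoxide whose C3 stereocentre must be made by displacement and carried through many steps, and a cut at C4–C5 needs a later reduction. The three-bond cut removes the ring and the C3 stereocentre in one operation and leaves three simple components, none with an O–O–H group. The forward reaction must ionise the methoxy group and not the peroxide, must have the cyclopropane attack before the cation decays, and must show a facial preference at C3.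

**5 from 2 and 3, and 2 from 1.** The C1–N bond is cut to lithium 3,3-dimethoxypropanoate 2 and 4-benzyl-1,3-oxazolidin-2-one 3, joined through mixed anhydride 4. Salt 2 comes from commercial methyl ester 1 by saponification. Both steps are routine and must only spare the acetal.

**11 from 10, 9, 8 and 6.** The O–CH3 bond is cut to cyclopropanol 10. The two ring bonds to the carbinol carbon are cut to methyl ester 9 (Kulinkovich disconnection). Ester 9 comes from acid 8, and the C–Si bond of 8 is cut to hex-5-ynoic acid 6 through dianion 7. The silyl group is asked to keep the alkyne away from titanium and from the methylating base.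

## Roads not taken

Alternative 1: Both C–O bonds of the peroxide would be made on a carbocycle in which C1 is still bonded to C6; C1–C6 would be cut afterwards by Baeyer–Villiger oxidation and methanolysis. In the forward key step, N-benzylcinchonidinium or N-benzylcinchoninium fluoride, whichever leads to the drawn enantiomer of A2, would desilylate silyl dienol ether A1 to a chiral ion pair of the cross-conjugated dienolate, which takes up dioxygen at C6; the peroxide anion then adds across the ring to the enone carbon C3 and gives the bridged peroxy ketone A2. Its merits are that absolute configuration would come from a catalyst, that the bridge transmits it to C3 without ambiguity, and that dioxygen is the peroxide source. Its weak points are several. The oxygenation passes through an α-peroxy ketone anion stage that is prone to C–C cleavage and to reduction. The transannular addition must build the strained dioxabicyclo[2.2.2]octane of A2 against a reversible retro-addition. Ion-pair control of oxygenation at a fully aliphatic quaternary centre is not assured. The Baeyer–Villiger excision and the methanolysis must then be run on A2 without O–O cleavage. On absolute control this road is better in principle, since it needs no auxiliary and no separation. The chosen plan sets against it a covalent auxiliary that guarantees separable isomers, a saturated monocyclic product formed directly, and three simple components in place of a linear cyclohexenone sequence.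

Alternative 2: Only C6–O1 is cut. In the forward key step, pyridinium p-toluenesulfonate in methanol would ionise the dimethyl ketal of hydroperoxide A3, and the C3 hydroperoxy oxygen closes reversibly on C6 to give dioxane A4 with the whole side chain in place. This is the best-precedented ring closure of the four, and it sets C6 by the same anomeric equilibrium that step 8 of the chosen plan uses; on certainty of the key step it is clearly better. Its weak points lie before and after the closure. The stereochemical problem moves into the preparation of A3, a secondary alkyl hydroperoxide of defined configuration made by displacement at a secondary centre, where elimination and partial loss of configuration compete. A3 must then be handled with an oxidisable enyne in the same molecule. C1 of A4 must still be raised from a silyl ether to an acid by deprotection and two oxidations in the presence of the peroxide, and the sequence is linear. The chosen plan sets against it convergence, the absence of any free hydroperoxide, and C3 control by an auxiliary in the ring-forming step. It pays with an unproven annulation.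

Alternative 3: The ring would be cut at C4=C5 of a dihydrodioxine, with both C–O bonds already present in an acyclic peroxyketal. In the forward key step, the second-generation Hoveyda–Grubbs catalyst would join C4 of the enoate and the vinyl carbon C5 of diene A5, with loss of the acrylate terminus, to give dihydrodioxine A6. Ruthenium alkylidenes tolerate dialkyl peroxides and six-membered ring closure is dependable, so the closure itself is safer than the chosen annulation. The weak points are three. The preparation of A5 again requires a configurationally defined secondary peroxide linkage, now allylic and γ to an ester, made intermolecularly at a vinyl-substituted ketal carbon. A6 has an allylic, acidified C3–H next to the O–O bond and is therefore open to base-induced Kornblum–DeLaMare cleavage. The C4=C5 bond of A6 must later be reduced without touching the O–O bond or the alkyne, which adds a step with a narrow choice of reagents. The chosen plan forms the saturated ring directly and needs no pre-formed peroxide stereocentre, but it cannot claim the precedent that ring-closing metathesis has.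

Key step: step 7

Assumption: the auxiliary is used as the enantiomer that delivers 3S, and its facial bias in step 7 rests on the chelate model given there. Because the two C3 series are diastereomers, the separation in step 8 delivers the 3S compound even if the bias is weak.

## Route

Step 1
Reactants: 1 methyl 3,3-dimethoxypropanoate
Product: 2 lithium 3,3-dimethoxypropanoate
Conditions: LiOH·H2O (1.0 equiv), THF/H2O, 0 °C to rt; evaporation, azeotropic drying with toluene
Reagents that add atoms: lithium hydroxide, [Li+].[OH-]
Why: Ester saponification; the acetal is inert to base, and the product is kept as its salt because the free β-acetal acid is acid-labile.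

Step 2
Reactants: 2 lithium 3,3-dimethoxypropanoate; 3 4-benzyl-1,3-oxazolidin-2-one (enantiomer giving 3S in step 7)
Product: 5 4-benzyl-3-(3,3-dimethoxypropanoyl)-1,3-oxazolidin-2-one, via mixed pivalic anhydride 4 (not isolated)
Conditions: t-BuCOCl (1.05 equiv), THF, −20 °C; then 3, Et3N, LiCl, −20 °C to rt
Reagents that add atoms: none
Why: N-Acylation of an oxazolidinone through a mixed pivalic anhydride with LiCl/Et3N activation; the nucleophile attacks the unhindered carbonyl and not the pivaloyl one.

Step 3
Reactants: 6 hex-5-ynoic acid
Product: 8 6-(triisopropylsilyl)hex-5-ynoic acid, via dilithiated hex-5-ynoic acid 7 (not isolated)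
Conditions: n-BuLi (2.1 equiv), THF, −78 °C; iPr3SiCl (1.1 equiv), −78 °C to rt; 1 M HCl work-up
Reagents that add atoms: chlorotriisopropylsilane, CC(C)[Si](Cl)(C(C)C)C(C)C
Why: C-Silylation of an acetylide: two equivalents of base give the carboxylate–acetylide dianion and the silyl chloride reacts at carbon; any silyl ester formed on oxygen is hydrolysed in the acidic work-up.

Step 4
Reactants: 8 6-(triisopropylsilyl)hex-5-ynoic acid
Product: 9 methyl 6-(triisopropylsilyl)hex-5-ynoate
Conditions: MeOH, H2SO4 (cat.), reflux
Reagents that add atoms: methanol, CO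
Why: Fischer esterification; an alkynylsilane with a bulky silyl group is stable to methanolic acid.

Step 5
Reactants: 9 methyl 6-(triisopropylsilyl)hex-5-ynoate
Product: 10 1-[5-(triisopropylsilyl)pent-4-yn-1-yl]cyclopropan-1-ol
Conditions: Ti(OiPr)4 (0.3 equiv), EtMgBr (2.6 equiv, slow addition), THF, 0 °C to rt; NH4Cl (aq)
Reagents that add atoms: ethylmagnesium bromide, CC[Mg]Br
Why: Kulinkovich cyclopropanation: the titanacyclopropane formed from EtMgBr and Ti(OiPr)4 adds twice to the ester carbonyl as a 1,2-dicarbanion; the bulky silyl group keeps the alkyne out of the titanium coordination sphere.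

Step 6
Reactants: 10 1-[5-(triisopropylsilyl)pent-4-yn-1-yl]cyclopropan-1-ol
Product: 11 1-methoxy-1-[5-(triisopropylsilyl)pent-4-yn-1-yl]cyclopropane
Conditions: NaH (1.3 equiv), MeI (3 equiv), THF/DMF, 0 °C to rt
Reagents that add atoms: iodomethane, CI
Why: Williamson O-methylation of the tertiary cyclopropanol; the alkoxide is trapped by MeI as it forms at low temperature, so opening of the cyclopropanolate to a ketone homoenolate should not compete.

Step 7
Reactants: 5 4-benzyl-3-(3,3-dimethoxypropanoyl)-1,3-oxazolidin-2-one; 11 1-methoxy-1-[5-(triisopropylsilyl)pent-4-yn-1-yl]cyclopropane; 12 bis(trimethylsilyl) peroxide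
Product: 14 4-benzyl-3-{[(3S)-6-methoxy-6-[5-(triisopropylsilyl)pent-4-yn-1-yl]-1,2-dioxan-3-yl]acetyl}-1,3-oxazolidin-2-one (both C6 epimers), via silylperoxy acetal 13 (not isolated)
Conditions: 12 (1.0 equiv), Me3SiOTf (5 mol%), CH2Cl2, −78 to −40 °C; then 11 (1.5 equiv), 2,6-di-tert-butyl-4-methylpyridine (0.2 equiv), SnCl4 (2.2 equiv, dropwise), −78 °C; NaHCO3 (aq)
Reagents that add atoms: none
Why: Proposed new method: Me3SiOTf ionises acetal 5 and the oxocarbenium ion is captured by 12 to give monoperoxyacetal 13 (C3–O2); SnCl4, one equivalent of which is held by the imide chelate, then removes the remaining methoxy group to give the C3 peroxycarbenium ion, a ring CH2 of 11 attacks it as a σ-nucleophile with cleavage of its bond to the methoxy-bearing carbon (C3–C4), and the silylperoxy oxygen captures the resulting C6 methoxycarbenium ion with loss of the silyl group as Me3SiOMe (C6–O1). The closest known reaction types are the SnCl4-mediated annulation of silylperoxy-derived peroxycarbenium ions with alkenes to 1,2-dioxolanes and the Prins-type opening of cyclopropanol ethers by oxocarbenium ions, in which the cyclopropane acts as a ketone homoenolate; their intermolecular union in a [3+3] sense is new. The dioxane closes in a 6-exo-trig mode on the exocyclic C=O+ bond of the methoxycarbenium ion. C3 is set in the C–C bond formation: in the SnCl4 chelate the acyl chain should lie in the chelate plane like an s-cis enoyl imide, so the benzyl group of the auxiliary screens one face and, with the enantiomer of 3 matched to the required configuration, attack on the other gives 3S; any facial leakage gives a diastereomer and not an enantiomer, and such 3R material travels with 14 until it is removed in step 8. C6 is formed under kinetic control in the ring closure and no element of the substrate is expected to direct it, so 14 is taken on as the mixture of its two C6 epimers and C6 is settled in step 8. The step needs ionisation at the methoxy group and not at the peroxide (secured by the greater basicity of the ether oxygen toward the tin Lewis acid), opening of the cyclopropane at a bond to the donor-bearing carbon (secured by the methoxy group) and an inert alkyne (secured by the silyl cap).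

Step 8
Reactants: 14 4-benzyl-3-{[(3S)-6-methoxy-6-[5-(triisopropylsilyl)pent-4-yn-1-yl]-1,2-dioxan-3-yl]acetyl}-1,3-oxazolidin-2-one (both C6 epimers)
Product: 15 4-benzyl-3-{[(3S,6R)-6-methoxy-6-[5-(triisopropylsilyl)pent-4-yn-1-yl]-1,2-dioxan-3-yl]acetyl}-1,3-oxazolidin-2-one
Conditions: pyridinium p-toluenesulfonate (0.2 equiv), MeOH, rt; chromatography
Reagents that add atoms: methanol, CO
Why: Acid-catalysed ketal exchange (anomeric equilibration): the C6 peroxyketal ionises reversibly and methanol re-adds under thermodynamic control, so C6 settles with methoxy axial (anomeric effect) and both carbon substituents equatorial, which is 6R when C3 is S, while C3 is not touched; ring-opened peroxy material from step 7 should reclose under the same conditions, and the diastereomeric 3R material from facial leakage in step 7 is removed here by chromatography or crystallisation.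

Step 9
Reactants: 15 4-benzyl-3-{[(3S,6R)-6-methoxy-6-[5-(triisopropylsilyl)pent-4-yn-1-yl]-1,2-dioxan-3-yl]acetyl}-1,3-oxazolidin-2-one
Product: 16 4-benzyl-3-{[(3S,6R)-6-methoxy-6-(pent-4-yn-1-yl)-1,2-dioxan-3-yl]acetyl}-1,3-oxazolidin-2-one
Conditions: Bu4NF (1.5 equiv), AcOH (1.5 equiv), THF, 0 °C to rt
Reagents that add atoms: none
Why: Fluoride-induced cleavage of the alkynyl C–Si bond; buffering with acetic acid should keep the medium too weakly basic to enolise the imide and expel the β-peroxide.

Step 10
Reactants: 17 undec-1-yne
Product: 19 (E)-1-iodoundec-1-ene, via alkenylzirconocene chloride 18 (not isolated)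
Conditions: Cp2Zr(H)Cl (1.2 equiv), CH2Cl2, rt; I2 (1.2 equiv), 0 °C
Reagents that add atoms: iodine, II
Why: Hydrozirconation adds Zr–H syn and with the metal at the terminal carbon; iodine cleaves the C–Zr bond with retention, so only the E-iodoalkene should form.

Step 11
Reactants: 16 4-benzyl-3-{[(3S,6R)-6-methoxy-6-(pent-4-yn-1-yl)-1,2-dioxan-3-yl]acetyl}-1,3-oxazolidin-2-one; 19 (E)-1-iodoundec-1-ene
Product: 20 4-benzyl-3-{[(3S,6R)-6-[(6E)-hexadec-6-en-4-yn-1-yl]-6-methoxy-1,2-dioxan-3-yl]acetyl}-1,3-oxazolidin-2-one
Conditions: Pd(PPh3)4 (3 mol%), CuI (6 mol%), Et3N, THF (degassed), rt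
Reagents that add atoms: none
Why: Sonogashira coupling of a terminal alkyne with an alkenyl iodide; the E geometry is retained through oxidative addition and reductive elimination, and mild room-temperature conditions of this kind are tolerated by dialkyl peroxides.

Step 12
Reactants: 20 4-benzyl-3-{[(3S,6R)-6-[(6E)-hexadec-6-en-4-yn-1-yl]-6-methoxy-1,2-dioxan-3-yl]acetyl}-1,3-oxazolidin-2-one
Product: 21 [(3S,6R)-6-[(6E)-hexadec-6-en-4-yn-1-yl]-6-methoxy-1,2-dioxan-3-yl]acetic acid (CNP0298534.1)
Conditions: LiOH (2 equiv), H2O2 (4 equiv), THF/H2O, 0 °C; Na2SO3 (aq); 1 M HCl to pH 4, 0 °C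
Reagents that add atoms: hydrogen peroxide, OO
Why: Hydroperoxide-mediated cleavage of the N-acyl oxazolidinone: LiOOH attacks the exocyclic carbonyl selectively and is too weakly basic to trigger β-elimination at C3, so neither stereocentre is touched and the auxiliary is recovered.

## Compound list

1 | methyl 3,3-dimethoxypropanoate | COC(=O)CC(OC)OC | starting material
2 | lithium 3,3-dimethoxypropanoate | [Li+].[O-]C(=O)CC(OC)OC | intermediate
3 | 4-benzyl-1,3-oxazolidin-2-one, single enantiomer (the auxiliary is written and drawn without its configuration here and in 5, 13–16 and 20) | O=C1NC(Cc2ccccc2)CO1 | starting material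
4 | 3,3-dimethoxypropanoic 2,2-dimethylpropanoic anhydride (not isolated) | COC(OC)CC(=O)OC(=O)C(C)(C)C | intermediate
5 | 4-benzyl-3-(3,3-dimethoxypropanoyl)-1,3-oxazolidin-2-one | COC(OC)CC(=O)N1C(Cc2ccccc2)COC1=O | intermediate
6 | hex-5-ynoic acid | C#CCCCC(=O)O | starting material
7 | dilithium salt of hex-5-ynoic acid, carboxylate and acetylide (not isolated) | [Li+].[Li+].[C-]#CCCCC(=O)[O-] | intermediate
8 | 6-(triisopropylsilyl)hex-5-ynoic acid | CC(C)[Si](C(C)C)(C(C)C)C#CCCCC(=O)O | intermediate
9 | methyl 6-(triisopropylsilyl)hex-5-ynoate | COC(=O)CCCC#C[Si](C(C)C)(C(C)C)C(C)C | intermediate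
10 | 1-[5-(triisopropylsilyl)pent-4-yn-1-yl]cyclopropan-1-ol | OC1(CCCC#C[Si](C(C)C)(C(C)C)C(C)C)CC1 | intermediate
11 | 1-methoxy-1-[5-(triisopropylsilyl)pent-4-yn-1-yl]cyclopropane | COC1(CCCC#C[Si](C(C)C)(C(C)C)C(C)C)CC1 | intermediate
12 | bis(trimethylsilyl) peroxide | C[Si](C)(C)OO[Si](C)(C)C | starting material
13 | 4-benzyl-3-[3-methoxy-3-(trimethylsilylperoxy)propanoyl]-1,3-oxazolidin-2-one, both configurations at the acetal carbon (not isolated) | COC(CC(=O)N1C(Cc2ccccc2)COC1=O)OO[Si](C)(C)C | intermediate
14 | 4-benzyl-3-{[(3S)-6-methoxy-6-[5-(triisopropylsilyl)pent-4-yn-1-yl]-1,2-dioxan-3-yl]acetyl}-1,3-oxazolidin-2-one, mixture of the two C6 epimers | CC(C)[Si](C(C)C)(C(C)C)C#CCCCC1(OC)CC[C@@H](CC(=O)N2C(Cc3ccccc3)COC2=O)OO1 | intermediate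
15 | 4-benzyl-3-{[(3S,6R)-6-methoxy-6-[5-(triisopropylsilyl)pent-4-yn-1-yl]-1,2-dioxan-3-yl]acetyl}-1,3-oxazolidin-2-one | CC(C)[Si](C(C)C)(C(C)C)C#CCCC[C@]1(OC)CC[C@@H](CC(=O)N2C(Cc3ccccc3)COC2=O)OO1 | intermediate
16 | 4-benzyl-3-{[(3S,6R)-6-methoxy-6-(pent-4-yn-1-yl)-1,2-dioxan-3-yl]acetyl}-1,3-oxazolidin-2-one | C#CCCC[C@]1(OC)CC[C@@H](CC(=O)N2C(Cc3ccccc3)COC2=O)OO1 | intermediate
17 | undec-1-yne | CCCCCCCCCC#C | starting material
18 | chlorobis(cyclopentadienyl)[(E)-undec-1-en-1-yl]zirconium (not isolated) | CCCCCCCCC/C=C/[Zr](Cl)(C1C=CC=C1)C1C=CC=C1 | intermediate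
19 | (E)-1-iodoundec-1-ene | CCCCCCCCC/C=C/I | intermediate
20 | 4-benzyl-3-{[(3S,6R)-6-[(6E)-hexadec-6-en-4-yn-1-yl]-6-methoxy-1,2-dioxan-3-yl]acetyl}-1,3-oxazolidin-2-one | CCCCCCCCC/C=C/C#CCCC[C@]1(OC)CC[C@@H](CC(=O)N2C(Cc3ccccc3)COC2=O)OO1 | intermediate
21 | [(3S,6R)-6-[(6E)-hexadec-6-en-4-yn-1-yl]-6-methoxy-1,2-dioxan-3-yl]acetic acid (CNP0298534.1) | CCCCCCCCC/C=C/C#CCCC[C@]1(OC)CC[C@@H](CC(=O)O)OO1 | target

## Step count, longest linear sequence and least certain steps

Total: 12 steps. Longest linear sequence: 9 steps, from 6 through steps 3, 4, 5, 6, 7, 8, 9, 11 and 12.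

**Step 7 (key step, proposed new method).** Three things are most likely to go wrong. The cyclopropane may be consumed by SnCl4 or by adventitious acid (stannylative or protic ring opening) before it meets the cation. The peroxycarbenium ion may decay by α-proton loss or by O–O heterolysis with migration. Facial selectivity at C3 may be poor, because the cation is separated from the auxiliary by a freely rotating methylene group.

The fallback uses known reactions only; it sets out from 9 and returns at step 9 with F14 in the role of 15, so it replaces steps 7 and 8. Ester 9 is converted with MeNH(OMe)·HCl and iPrMgCl into N-methoxy-N-methyl-6-(triisopropylsilyl)hex-5-ynamide F1. But-3-enylmagnesium bromide then gives 10-(triisopropylsilyl)dec-1-en-9-yn-5-one F2. Cross-metathesis with methyl acrylate under the second-generation Hoveyda–Grubbs catalyst gives methyl (2E)-6-oxo-11-(triisopropylsilyl)undec-2-en-10-ynoate F3. Urea–hydrogen peroxide with Sc(OTf)3 in methanol converts the ketone into methyl (2E)-6-hydroperoxy-6-methoxy-11-(triisopropylsilyl)undec-2-en-10-ynoate F4. Et2NH in CF3CH2OH closes the ring by intramolecular conjugate addition of the hydroperoxide, giving methyl {6-methoxy-6-[5-(triisopropylsilyl)pent-4-yn-1-yl]-1,2-dioxan-3-yl}acetate F5 as a racemic mixture of both relative configurations. Pyridinium p-toluenesulfonate in methanol converges it on rac-methyl {(3S,6R)-6-methoxy-6-[5-(triisopropylsilyl)pent-4-yn-1-yl]-1,2-dioxan-3-yl}acetate F6. LiOH gives rac-{(3S,6R)-6-methoxy-6-[5-(triisopropylsilyl)pent-4-yn-1-yl]-1,2-dioxan-3-yl}acetic acid F7. Activation with t-BuCOCl gives the racemic pivalic mixed anhydride F8, and acylation of (4S)-4-benzyl-1,3-oxazolidin-2-one F13 (Et3N, LiCl) gives the (3S,6R) imide F14 together with its diastereomer (4S)-4-benzyl-3-{[(3R,6S)-6-methoxy-6-[5-(triisopropylsilyl)pent-4-yn-1-yl]-1,2-dioxan-3-yl]acetyl}-1,3-oxazolidin-2-one F9, from which F14 is separated by chromatography. This fallback has no facial selectivity at all and rests entirely on the separation.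

**Step 5.** The most likely failure is engagement of the alkyne by the low-valent titanium intermediates (complexation, carbometallation or intramolecular acyl substitution) in competition with the ester. The fallback sets out from 9 and returns at 11 without a cyclopropanol or a Grignard reagent. Methylenation of the ester carbonyl with Cp2Ti(μ-Cl)(μ-CH2)AlMe2 (pyridine, THF, −40 °C) gives the enol ether (6-methoxyhept-6-en-1-yn-1-yl)tri(propan-2-yl)silane F10. Simmons–Smith cyclopropanation (Et2Zn, CH2I2, CH2Cl2, 0 °C) then converts F10 directly into 11.

**Step 9.** The most likely failure is base-induced β-elimination of the peroxide from the imide enolate, with ring opening and loss of configurational integrity at C3, or attack of fluoride on the imide. The fallback sets out from 15 and returns at 21 by changing the order of events, so that fluoride meets a non-enolisable carboxylate. LiOH/H2O2 first removes the auxiliary to give {(3S,6R)-6-methoxy-6-[5-(triisopropylsilyl)pent-4-yn-1-yl]-1,2-dioxan-3-yl}acetic acid F11. Bu4NF in THF then gives {(3S,6R)-6-methoxy-6-(pent-4-yn-1-yl)-1,2-dioxan-3-yl}acetic acid F12. Sonogashira coupling of F12 with 19 (Pd(PPh3)4, CuI, excess Et3N) gives 21.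

## Further compounds

F1 | step 7 | N-methoxy-N-methyl-6-(triisopropylsilyl)hex-5-ynamide | CON(C)C(=O)CCCC#C[Si](C(C)C)(C(C)C)C(C)C
F2 | step 7 | 10-(triisopropylsilyl)dec-1-en-9-yn-5-one | C=CCCC(=O)CCCC#C[Si](C(C)C)(C(C)C)C(C)C
F3 | step 7 | methyl (2E)-6-oxo-11-(triisopropylsilyl)undec-2-en-10-ynoate | COC(=O)/C=C/CCC(=O)CCCC#C[Si](C(C)C)(C(C)C)C(C)C
F4 | step 7 | methyl (2E)-6-hydroperoxy-6-methoxy-11-(triisopropylsilyl)undec-2-en-10-ynoate, racemic | COC(=O)/C=C/CCC(OC)(OO)CCCC#C[Si](C(C)C)(C(C)C)C(C)C
F5 | step 7 | methyl {6-methoxy-6-[5-(triisopropylsilyl)pent-4-yn-1-yl]-1,2-dioxan-3-yl}acetate, racemic, both relative configurations | CC(C)[Si](C(C)C)(C(C)C)C#CCCCC1(OC)CCC(CC(=O)OC)OO1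
F6 | step 7 | rac-methyl {(3S,6R)-6-methoxy-6-[5-(triisopropylsilyl)pent-4-yn-1-yl]-1,2-dioxan-3-yl}acetate, both enantiomers | CC(C)[Si](C(C)C)(C(C)C)C#CCCC[C@]1(OC)CC[C@@H](CC(=O)OC)OO1.CC(C)[Si](C(C)C)(C(C)C)C#CCCC[C@@]1(OC)CC[C@H](CC(=O)OC)OO1
F7 | step 7 | rac-{(3S,6R)-6-methoxy-6-[5-(triisopropylsilyl)pent-4-yn-1-yl]-1,2-dioxan-3-yl}acetic acid, both enantiomers | CC(C)[Si](C(C)C)(C(C)C)C#CCCC[C@]1(OC)CC[C@@H](CC(=O)O)OO1.CC(C)[Si](C(C)C)(C(C)C)C#CCCC[C@@]1(OC)CC[C@H](CC(=O)O)OO1
F8 | step 7 | rac-{(3S,6R)-6-methoxy-6-[5-(triisopropylsilyl)pent-4-yn-1-yl]-1,2-dioxan-3-yl}acetic 2,2-dimethylpropanoic anhydride, both enantiomers | CC(C)[Si](C(C)C)(C(C)C)C#CCCC[C@]1(OC)CC[C@@H](CC(=O)OC(=O)C(C)(C)C)OO1.CC(C)[Si](C(C)C)(C(C)C)C#CCCC[C@@]1(OC)CC[C@H](CC(=O)OC(=O)C(C)(C)C)OO1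
F9 | step 7 | (4S)-4-benzyl-3-{[(3R,6S)-6-methoxy-6-[5-(triisopropylsilyl)pent-4-yn-1-yl]-1,2-dioxan-3-yl]acetyl}-1,3-oxazolidin-2-one | CC(C)[Si](C(C)C)(C(C)C)C#CCCC[C@@]1(OC)CC[C@H](CC(=O)N2[C@@H](Cc3ccccc3)COC2=O)OO1
F10 | step 5 | (6-methoxyhept-6-en-1-yn-1-yl)tri(propan-2-yl)silane | C=C(OC)CCCC#C[Si](C(C)C)(C(C)C)C(C)C
F11 | step 9 | {(3S,6R)-6-methoxy-6-[5-(triisopropylsilyl)pent-4-yn-1-yl]-1,2-dioxan-3-yl}acetic acid | CC(C)[Si](C(C)C)(C(C)C)C#CCCC[C@]1(OC)CC[C@@H](CC(=O)O)OO1
F12 | step 9 | {(3S,6R)-6-methoxy-6-(pent-4-yn-1-yl)-1,2-dioxan-3-yl}acetic acid | C#CCCC[C@]1(OC)CC[C@@H](CC(=O)O)OO1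
F13 | step 7 | (4S)-4-benzyl-1,3-oxazolidin-2-one | O=C1N[C@@H](Cc2ccccc2)CO1
F14 | step 7 | (4S)-4-benzyl-3-{[(3S,6R)-6-methoxy-6-[5-(triisopropylsilyl)pent-4-yn-1-yl]-1,2-dioxan-3-yl]acetyl}-1,3-oxazolidin-2-one, from F8 and F13 | CC(C)[Si](C(C)C)(C(C)C)C#CCCC[C@]1(OC)CC[C@@H](CC(=O)N2[C@@H](Cc3ccccc3)COC2=O)OO1
A1 | alternative 1 | trimethyl({2-[5-(triisopropylsilyl)pent-4-yn-1-yl]cyclohexa-1,5-dien-1-yl}oxy)silane | C[Si](C)(C)OC1=C(CCCC#C[Si](C(C)C)(C(C)C)C(C)C)CCC=C1
A2 | alternative 1 | 4-[5-(triisopropylsilyl)pent-4-yn-1-yl]-2,3-dioxabicyclo[2.2.2]octan-5-one, single enantiomer as in the SMILES | CC(C)[Si](C(C)C)(C(C)C)C#CCCC[C@]1(C(=O)C2)CC[C@@H]2OO1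
A3 | alternative 2 | tert-butyl{[(3S,12E)-3-hydroperoxy-6,6-dimethoxydocos-12-en-10-yn-1-yl]oxy}diphenylsilane | CCCCCCCCC/C=C/C#CCCCC(OC)(OC)CC[C@@H](CCO[Si](c1ccccc1)(c1ccccc1)C(C)(C)C)OO
A4 | alternative 2 | tert-butyl{2-[(3S,6R)-6-[(6E)-hexadec-6-en-4-yn-1-yl]-6-methoxy-1,2-dioxan-3-yl]ethoxy}diphenylsilane | CCCCCCCCC/C=C/C#CCCC[C@]1(OC)CC[C@@H](CCO[Si](c2ccccc2)(c2ccccc2)C(C)(C)C)OO1
A5 | alternative 3 | dimethyl (2E)-4-({3-methoxy-8-[tri(propan-2-yl)silyl]oct-1-en-7-yn-3-yl}peroxy)hex-2-enedioate, peroxy-bearing carbon configured as C3 of the target, mixture at the ketal carbon | C=CC(OC)(CCCC#C[Si](C(C)C)(C(C)C)C(C)C)OO[C@H](CC(=O)OC)/C=C/C(=O)OC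
A6 | alternative 3 | methyl {6-methoxy-6-[5-(triisopropylsilyl)pent-4-yn-1-yl]-3,6-dihydro-1,2-dioxin-3-yl}acetate, both centres arranged as in the target | CC(C)[Si](C(C)C)(C(C)C)C#CCCC[C@]1(OC)C=C[C@@H](CC(=O)OC)OO1
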